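## Retrosynthetic overview

1. Feature: counting from the ester carbon C1, the 1,2-dioxane (C3, C4, C5, C6 and the O–O pair) has its C3–O bond β to the C1 carbonyl, so C1–C2–C3 and that oxygen position are the atoms of an oxetan-2-one whose alkyl C–O bond at C3 can be displaced by the peroxide oxygen carried by C6.
2. Disconnections: C11–C12 (Sonogashira coupling of a dioxane alkyne with (1E)-1-iodoundeca-1,10-diene); C3–O(peroxide) (intramolecular opening of a (4R)-β-lactone by the C6 hydroperoxy ketal, inversion giving 3S); the C6 hydroperoxy ketal from a C6 methylidene group (ozonolysis in methanol).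
3. The lactone comes from a 4-methylidene aldehyde and ketene (alkaloid-catalysed [2+2]); the aldehyde comes from an orthoester Claisen rearrangement of a 2-substituted allyl alcohol made by carbomagnesiation of propargyl alcohol.
4. Ring order: the oxetan-2-one first (step 5), then the 1,2-dioxane (step 7), formed as the four-membered ring opens; C6 is corrected afterwards by acid equilibration to the axial-methoxy epimer.

Key step: step 7

Assumption: O-trimethylsilylquinidine is taken as the pseudoenantiomeric catalyst that delivers the (4R)-lactone from an unbranched aldehyde. If a first run (methanolysis to the β-hydroxy ester, Mosher ester analysis) should show the opposite sense, O-trimethylsilylquinine would replace it with no other change.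

Remark: the hydroperoxide and peroxides from step 6 onward would be handled cold, in solution where possible and on small scale.

## Route

Step 1
Reactants: 1 5-chloropent-1-yne
Product: 3 (5-chloropent-1-yn-1-yl)tri(propan-2-yl)silane, via lithium acetylide 2 (not isolated)
Conditions: n-BuLi (1.05 equiv), THF, −78 °C; then i-Pr3SiCl, −78 °C → rt
Reagents that add atoms: chlorotri(propan-2-yl)silane, CC(C)[Si](Cl)(C(C)C)C(C)C
Why: Deprotonation of the terminal alkyne and C-silylation of the lithium acetylide (alkynylsilane formation) should be clean because the primary chloride is inert to the acetylide in THF without a dipolar cosolvent, and the bulky silyl group then shields the alkyne through Grignard formation, ozonolysis and base.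

Step 2
Reactants: 3 (5-chloropent-1-yn-1-yl)tri(propan-2-yl)silane (2.5 equiv relative to 4); 4 prop-2-yn-1-ol
Product: 7 2-methylidene-7-[tri(propan-2-yl)silyl]hept-6-yn-1-ol, via Grignard reagent 5 (not isolated), via alkenylmagnesium alkoxide 6 (not isolated)
Conditions: Mg turnings, BrCH2CH2Br (cat.), THF, 60 °C; then 4, CuI (10 mol%), THF/Et2O, −10 °C → rt; aq NH4Cl
Reagents that add atoms: none
Why: The primary chloride inserts magnesium, and the resulting Grignard reagent adds under CuI catalysis across the magnesium alkoxide of propargyl alcohol (hydroxyl-directed anti-carbomagnesiation of a propargylic alcohol), the carbon group going to C2 and magnesium to C3 in a five-membered chelate, so that protonation should give the 2-substituted allyl alcohol regioselectively, one equivalent of the reagent being spent as base on the hydroxyl group.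

Step 3
Reactants: 7 2-methylidene-7-[tri(propan-2-yl)silyl]hept-6-yn-1-ol
Product: 9 ethyl 4-methylidene-9-[tri(propan-2-yl)silyl]non-8-ynoate, via ketene acetal 8 (not isolated)
Conditions: MeC(OEt)3 (6 equiv), EtCO2H (5 mol%), 140 °C, EtOH distilled off
Reagents that add atoms: triethyl orthoacetate, CC(OCC)(OCC)OCC
Why: Johnson–Claisen (orthoester Claisen) rearrangement, in which acid-catalysed exchange and loss of ethanol give the ketene acetal whose [3,3]-sigmatropic shift attaches the two-carbon ester arm at the former alkene terminus and leaves the 1,1-disubstituted alkene that later becomes C6, with no stereocentre or alkene geometry at stake.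

Step 4
Reactants: 9 ethyl 4-methylidene-9-[tri(propan-2-yl)silyl]non-8-ynoate
Product: 11 4-methylidene-9-[tri(propan-2-yl)silyl]non-8-ynal, via aluminium hemiacetal 10 (not isolated)
Conditions: i-Bu2AlH (1.05 equiv), CH2Cl2, −78 °C; MeOH, then aq potassium sodium tartrate
Reagents that add atoms: none
Why: Partial reduction of the ester with one equivalent of i-Bu2AlH at −78 °C should stop at the tetrahedral aluminium hemiacetal, which releases the aldehyde only on work-up, while the alkene and the silylalkyne are inert to the hydride at this temperature.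

Step 5
Reactants: 11 4-methylidene-9-[tri(propan-2-yl)silyl]non-8-ynal; 12 acetyl chloride (2 equiv, added slowly)
Product: 14 (4R)-4-{3-methylidene-8-[tri(propan-2-yl)silyl]oct-7-yn-1-yl}oxetan-2-one, via ketene 13 (not isolated)
Conditions: O-trimethylsilylquinidine (10 mol%), LiClO4 (1 equiv), i-Pr2NEt (2.5 equiv), CH2Cl2/Et2O, −78 °C
Reagents that add atoms: none
Why: Acyl halide–aldehyde cyclocondensation (alkaloid-catalysed ketene–aldehyde [2+2] cycloaddition), in which ketene formed from acetyl chloride and the amine adds to the alkaloid to give a chiral ammonium enolate that undergoes lithium-templated aldol addition and lactonisation, the catalyst selecting the aldehyde face so that the future C3 is created as the (4R)-lactone carbon.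

Step 6
Reactants: 14 (4R)-4-{3-methylidene-8-[tri(propan-2-yl)silyl]oct-7-yn-1-yl}oxetan-2-one
Product: 16 (4R)-4-{3-hydroperoxy-3-methoxy-8-[tri(propan-2-yl)silyl]oct-7-yn-1-yl}oxetan-2-one (both C6 epimers), via carbonyl oxide 15 (not isolated)
Conditions: O3/O2, CH2Cl2/MeOH (3:1), −78 °C, Sudan Red 7B end point; N2 purge, cold concentration, used at once
Reagents that add atoms: ozone, [O-][O+]=O; methanol, CO
Why: Ozonolysis in methanol, in which the electron-rich 1,1-disubstituted alkene should react far faster than the hindered silylalkyne, the primary ozonide cleaves to formaldehyde and the ketone-derived carbonyl oxide, and methanol traps the latter as the α-methoxy hydroperoxide, C6 forming without selectivity and the lactone stereocentre staying untouched.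

Step 7
Reactants: 16 (4R)-4-{3-hydroperoxy-3-methoxy-8-[tri(propan-2-yl)silyl]oct-7-yn-1-yl}oxetan-2-one (both C6 epimers)
Product: 19 2-[(3S)-6-methoxy-6-{5-[tri(propan-2-yl)silyl]pent-4-yn-1-yl}-1,2-dioxan-3-yl]acetic acid (both C6 epimers), via caesium peroxide 17 (not isolated), via caesium carboxylate 18 (not isolated)
Conditions: Cs2CO3 (1.2 equiv), DMF (0.01 M), −20 → 0 °C; then cold 1 M HCl to pH 3, extraction
Reagents that add atoms: none
Why: Proposed new method: Cs2CO3 deprotonates the C6 hydroperoxy ketal and the terminal peroxide oxygen attacks the lactone alkyl carbon (C3 of the chain) from the face opposite the lactone oxygen, an intramolecular SN2 displacement that expels the C1 carboxylate and is driven by release of the oxetanone strain. The closest known reaction types are the alkyl–oxygen opening of 4-alkyl β-lactones by soft heteroatom nucleophiles (azide, thiolate, sulfonamide anions) with inversion and the base-mediated cyclisation of hydroperoxy ketals onto secondary sulfonates; their combination on a β-lactone has not been shown. The 1,2-dioxane closes in a 6-exo-tet mode through a chair-like transition state. The one new stereocentre, C3, is fixed as S by inversion of the (4R)-lactone carbon, so the control element is the lactone configuration from step 5, while C6 stays a mixture that step 8 corrects. The step needs alkyl over acyl attack and substitution over enolisation or E1cB opening to the unsaturated carboxylate: acyl attack would demand an eight-membered perester ring, and the weak heterogeneous base, low temperature and high dilution disfavour elimination and carboxylate-initiated oligomerisation.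

Step 8
Reactants: 19 2-[(3S)-6-methoxy-6-{5-[tri(propan-2-yl)silyl]pent-4-yn-1-yl}-1,2-dioxan-3-yl]acetic acid (both C6 epimers)
Product: 20 methyl 2-[(3S,6R)-6-methoxy-6-{5-[tri(propan-2-yl)silyl]pent-4-yn-1-yl}-1,2-dioxan-3-yl]acetate
Conditions: HCl (0.2 M) in dry MeOH, 0 °C → rt; NaHCO3; chromatography, minor C6 epimer resubmitted
Reagents that add atoms: methanol, CO
Why: Fischer esterification of the primary acid takes place in the same acidic methanol that reversibly ionises the C6 methoxy group (acid-catalysed transketalisation), so the C6 epimers should equilibrate toward the anomerically stabilised chair with axial methoxy and both carbon substituents equatorial, which is the (3S,6R) isomer, C3 not being epimerisable under acid.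

Step 9
Reactants: 20 methyl 2-[(3S,6R)-6-methoxy-6-{5-[tri(propan-2-yl)silyl]pent-4-yn-1-yl}-1,2-dioxan-3-yl]acetate
Product: 21 methyl 2-[(3S,6R)-6-methoxy-6-(pent-4-yn-1-yl)-1,2-dioxan-3-yl]acetate
Conditions: Bu4NF (2 equiv), AcOH (2 equiv), THF, 0 °C → rt
Reagents that add atoms: none
Why: Fluoride-induced protodesilylation of the alkynylsilane, with acetic acid buffering so that the medium does not become basic enough for retro-oxa-Michael opening of the β-peroxy ester, which would erode C3.

Step 10
Reactants: 22 dec-9-en-1-ol
Product: 23 dec-9-enal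
Conditions: PhI(OAc)2 (1.1 equiv), TEMPO (10 mol%), CH2Cl2, rt
Reagents that add atoms: none
Why: TEMPO-catalysed oxidation with PhI(OAc)2 should take the primary alcohol to the aldehyde without over-oxidation and leave the terminal alkene alone.

Step 11
Reactants: 23 dec-9-enal
Product: 24 (1E)-1-iodoundeca-1,10-diene
Conditions: CrCl2 (6 equiv), CHI3 (2 equiv), THF/1,4-dioxane, 0 °C → rt
Reagents that add atoms: iodoform, IC(I)I
Why: Takai olefination, in which the geminal dichromium species formed from iodoform and CrCl2 adds to the aldehyde and eliminates to give predominantly the (E)-iodoalkene, the terminal alkene being a spectator and any Z isomer being removed on AgNO3-impregnated silica.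

Step 12
Reactants: 21 methyl 2-[(3S,6R)-6-methoxy-6-(pent-4-yn-1-yl)-1,2-dioxan-3-yl]acetate; 24 (1E)-1-iodoundeca-1,10-diene
Product: 25 methyl 2-[(3S,6R)-6-[(6E)-hexadeca-6,15-dien-4-yn-1-yl]-6-methoxy-1,2-dioxan-3-yl]acetate
Conditions: PdCl2(PPh3)2 (5 mol%), CuI (10 mol%), Et3N, THF (degassed), rt, dark
Reagents that add atoms: none
Why: Sonogashira coupling of the terminal alkyne with the (E)-alkenyl iodide should proceed at room temperature with retention of alkene geometry, under conditions (weak amine base, no added free phosphine) mild enough for the dialkyl peroxide and the β-peroxy ester to survive.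

## Compound list

1 | 5-chloropent-1-yne | C#CCCCCl | starting material
2 | lithium 5-chloropent-1-yn-1-ide | [Li]C#CCCCCl | intermediate (not isolated)
3 | (5-chloropent-1-yn-1-yl)tri(propan-2-yl)silane | CC(C)[Si](C(C)C)(C(C)C)C#CCCCCl | intermediate
4 | prop-2-yn-1-ol (propargyl alcohol) | C#CCO | starting material
5 | {5-[tri(propan-2-yl)silyl]pent-4-yn-1-yl}magnesium chloride | CC(C)[Si](C(C)C)(C(C)C)C#CCCC[Mg]Cl | intermediate (not isolated)
6 | alkenylmagnesium alkoxide, Mg on C3 cis to the CH2O–Mg group | Cl[Mg]/C=C(\CO[Mg]Cl)CCCC#C[Si](C(C)C)(C(C)C)C(C)C | intermediate (not isolated)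
7 | 2-methylidene-7-[tri(propan-2-yl)silyl]hept-6-yn-1-ol | C=C(CO)CCCC#C[Si](C(C)C)(C(C)C)C(C)C | intermediate
8 | 1-ethoxyvinyl ether of 7 (ketene acetal) | C=C(OCC)OCC(=C)CCCC#C[Si](C(C)C)(C(C)C)C(C)C | intermediate (not isolated)
9 | ethyl 4-methylidene-9-[tri(propan-2-yl)silyl]non-8-ynoate | CCOC(=O)CCC(=C)CCCC#C[Si](C(C)C)(C(C)C)C(C)C | intermediate
10 | diisobutylaluminium hemiacetal of 9 | CCOC(CCC(=C)CCCC#C[Si](C(C)C)(C(C)C)C(C)C)O[Al](CC(C)C)CC(C)C | intermediate (not isolated)
11 | 4-methylidene-9-[tri(propan-2-yl)silyl]non-8-ynal | O=CCCC(=C)CCCC#C[Si](C(C)C)(C(C)C)C(C)C | intermediate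
12 | acetyl chloride | CC(=O)Cl | starting material
13 | ketene | C=C=O | intermediate (not isolated)
14 | (4R)-4-{3-methylidene-8-[tri(propan-2-yl)silyl]oct-7-yn-1-yl}oxetan-2-one | C=C(CC[C@@H]1CC(=O)O1)CCCC#C[Si](C(C)C)(C(C)C)C(C)C | intermediate
15 | carbonyl oxide at C6 of the (4R)-lactone | [O-][O+]=C(CC[C@@H]1CC(=O)O1)CCCC#C[Si](C(C)C)(C(C)C)C(C)C | intermediate (not isolated)
16 | (4R)-4-{3-hydroperoxy-3-methoxy-8-[tri(propan-2-yl)silyl]oct-7-yn-1-yl}oxetan-2-one, both C6 epimers | CC(C)[Si](C(C)C)(C(C)C)C#CCCCC(OC)(OO)CC[C@@H]1CC(=O)O1 | intermediate (key-step precursor)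
17 | caesium peroxide of 16 | [Cs+].[O-]OC(OC)(CCCC#C[Si](C(C)C)(C(C)C)C(C)C)CC[C@@H]1CC(=O)O1 | intermediate (not isolated)
18 | caesium 2-[(3S)-6-methoxy-6-{5-[tri(propan-2-yl)silyl]pent-4-yn-1-yl}-1,2-dioxan-3-yl]acetate, both C6 epimers | [Cs+].[O-]C(=O)C[C@@H]1CCC(OC)(CCCC#C[Si](C(C)C)(C(C)C)C(C)C)OO1 | intermediate (not isolated)
19 | 2-[(3S)-6-methoxy-6-{5-[tri(propan-2-yl)silyl]pent-4-yn-1-yl}-1,2-dioxan-3-yl]acetic acid, both C6 epimers | CC(C)[Si](C(C)C)(C(C)C)C#CCCCC1(OC)CC[C@@H](CC(=O)O)OO1 | intermediate (key-step product)
20 | methyl 2-[(3S,6R)-6-methoxy-6-{5-[tri(propan-2-yl)silyl]pent-4-yn-1-yl}-1,2-dioxan-3-yl]acetate | CC(C)[Si](C(C)C)(C(C)C)C#CCCC[C@]1(OC)CC[C@@H](CC(=O)OC)OO1 | intermediate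
21 | methyl 2-[(3S,6R)-6-methoxy-6-(pent-4-yn-1-yl)-1,2-dioxan-3-yl]acetate | C#CCCC[C@]1(OC)CC[C@@H](CC(=O)OC)OO1 | intermediate
22 | dec-9-en-1-ol | C=CCCCCCCCCO | starting material
23 | dec-9-enal | C=CCCCCCCCC=O | intermediate
24 | (1E)-1-iodoundeca-1,10-diene | C=CCCCCCCC/C=C/I | intermediate
25 | methyl 2-[(3S,6R)-6-[(6E)-hexadeca-6,15-dien-4-yn-1-yl]-6-methoxy-1,2-dioxan-3-yl]acetate | C=CCCCCCCC/C=C/C#CCCC[C@]1(OC)CC[C@@H](CC(=O)OC)OO1 | target

## Step count and risks

Total step count: 12. Longest linear sequence: 10 (steps 1 to 9, then step 12); steps 10 and 11 form the two-step side branch.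

Steps most likely to fail:

First, step 7. The peroxide anion may not displace at the secondary lactone carbon fast enough, so that base-induced opening to the unsaturated carboxylate (which would lose the C3 information) or carboxylate-initiated oligomerisation of the lactone takes over. The fallback uses known chemistry and sets out from lactone 14. LiAlH4 in THF at 0 °C would reduce the lactone to (3R)-6-methylidene-11-[tri(propan-2-yl)silyl]undec-10-yne-1,3-diol F1. TBSCl and imidazole would silylate the primary hydroxyl to give the mono-silyl ether F2, and MsCl with Et3N would give the secondary mesylate F3. Ozonolysis in CH2Cl2/MeOH as in step 6 would give the hydroperoxy ketal mesylate F4. KOt-Bu with 18-crown-6 in toluene at 0 °C would close the 1,2-dioxane by intramolecular displacement of the mesylate with inversion, giving the (3S)-dioxane silyl ether F5. HF·pyridine would free the primary dioxane alcohol F6 without touching the alkynylsilane, and TEMPO with PhI(OAc)2 in aqueous MeCN would oxidise it to the acid, coming back to the route at 19.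

Second, step 6. Ozone may attack the silylalkyne once the alkene is consumed, or the hydroperoxy ketal and the lactone may degrade during the cold solvent exchange. The fallback sets out from 14 and avoids ozone. Lemieux–Johnson cleavage (OsO4 cat., NaIO4, 2,6-lutidine, dioxane/water), which leaves alkynes alone, would give the (4R)-keto lactone F7. Iodine-catalysed perhydrolysis of the ketone (H2O2, I2 10 mol%, MeOH, rt) would then give the methoxy hydroperoxide, coming back to the route at 16.

Third, step 8. Stereoconvergence at C6 may be incomplete, or the acid may open the peroxyketal ring to an acyclic dimethyl ketal and a C3 hydroperoxide. The fallback sets out from 19 and separates esterification from the C6 correction. Me3SiCHN2 in MeOH/toluene at 0 °C would methylate the acid without acid catalysis, giving 20 together with the (3S,6S)-epimeric methyl ester F8, which would be separated on silica. F8 would then be treated with MeOSiMe3 and catalytic Me3SiOTf in CH2Cl2 at −78 °C, where ionisation at C6 and kinetically controlled axial return of methoxide (Lewis acid-mediated substitution of an alkoxy-1,2-dioxane) would convert it to the axial-methoxy isomer, coming back to the route at 20.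

## Further compounds

F1 | step 7 | (3R)-6-methylidene-11-[tri(propan-2-yl)silyl]undec-10-yne-1,3-diol | OCC[C@H](O)CCC(=C)CCCC#C[Si](C(C)C)(C(C)C)C(C)C
F2 | step 7 | (3R)-1-[(tert-butyldimethylsilyl)oxy]-6-methylidene-11-[tri(propan-2-yl)silyl]undec-10-yn-3-ol | CC(C)(C)[Si](C)(C)OCC[C@H](O)CCC(=C)CCCC#C[Si](C(C)C)(C(C)C)C(C)C
F3 | step 7 | (3R)-1-[(tert-butyldimethylsilyl)oxy]-6-methylidene-11-[tri(propan-2-yl)silyl]undec-10-yn-3-yl methanesulfonate | CC(C)(C)[Si](C)(C)OCC[C@H](OS(C)(=O)=O)CCC(=C)CCCC#C[Si](C(C)C)(C(C)C)C(C)C
F4 | step 7 | (3R)-1-[(tert-butyldimethylsilyl)oxy]-6-hydroperoxy-6-methoxy-11-[tri(propan-2-yl)silyl]undec-10-yn-3-yl methanesulfonate, both C6 epimers | CC(C)(C)[Si](C)(C)OCC[C@H](OS(C)(=O)=O)CCC(OC)(OO)CCCC#C[Si](C(C)C)(C(C)C)C(C)C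
F5 | step 7 | tert-butyl{2-[(3S)-6-methoxy-6-{5-[tri(propan-2-yl)silyl]pent-4-yn-1-yl}-1,2-dioxan-3-yl]ethoxy}dimethylsilane, both C6 epimers | CC(C)(C)[Si](C)(C)OCC[C@@H]1CCC(OC)(CCCC#C[Si](C(C)C)(C(C)C)C(C)C)OO1
F6 | step 7 | 2-[(3S)-6-methoxy-6-{5-[tri(propan-2-yl)silyl]pent-4-yn-1-yl}-1,2-dioxan-3-yl]ethan-1-ol, both C6 epimers | OCC[C@@H]1CCC(OC)(CCCC#C[Si](C(C)C)(C(C)C)C(C)C)OO1
F7 | step 6 | (4R)-4-{3-oxo-8-[tri(propan-2-yl)silyl]oct-7-yn-1-yl}oxetan-2-one | O=C(CC[C@@H]1CC(=O)O1)CCCC#C[Si](C(C)C)(C(C)C)C(C)C
F8 | step 8 | methyl 2-[(3S,6S)-6-methoxy-6-{5-[tri(propan-2-yl)silyl]pent-4-yn-1-yl}-1,2-dioxan-3-yl]acetate | CC(C)[Si](C(C)C)(C(C)C)C#CCCC[C@@]1(OC)CC[C@@H](CC(=O)OC)OO1
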